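**Plan** (chamigrene locants: ring B = C1–C5 with C2 = CHBr and C3 = CMeCl; C6 = spiro atom; ring A = C6–C11 with C7 = the ring carbon that carries the exocyclic CH2, C10 = CHBr, C11 = CMe2)
1. Retrosynthesis: the cis C2–Br/C3–Cl pair goes back through a trans chlorohydrin to the C2=C3 epoxide; the C7 methylidene goes back to a C7 ketone; ring B is cut at C1–C6 and C4–C5 (isoprene plus the exocyclic enone of ring A); ring A is cut at C10–C11 to an open-chain gem-dibromide that carries an isopropylidene β-keto phosphonate.
2. Enabling feature: C11 lies between C10 and the future spiro atom C6. While C6 is still sp2 and flanked by the C7 ketone and a phosphoryl helper, C11 is the β-carbon of a doubly activated isopropylidene acceptor placed 1,6 to C10. A C10 α-bromo radical (from CHBr2) and C11, both electrophilic carbons in the precursor, can therefore be joined in a 6-endo radical closure that makes the neopentylic C–Br carbon and the quaternary carbon together.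
3. Forward order: chain from a keto phosphonate, allyl bromide and acetone; ring A by the radical closure; phosphonate turned into the exocyclic enone; ring B by Diels–Alder; methylenation; ring-B halogens last.
4. Stereochemistry: C10 arises in the ring closure as a racemate; C6 is relayed from C10 in the Diels–Alder; the absolute configuration and the C2/C3 face come from a Shi epoxidation that turns the two enantiomers into separable diastereomers; C3 and then C2 are set by two SN2 inversions.

Key step: step 5

Remark: the target SMILES is read as (2S,3R,6R,10R) with C2–Br and C3–Cl cis on ring B (C3 methyl trans to C2–Br), so an anti bromochlorination of the ring-B alkene is not used; racemic intermediates are drawn as the enantiomer that is carried on.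

Step 1
Reactants: 1 diethyl (2-oxopropyl)phosphonate; 2 allyl bromide
Product: 4 diethyl (2-oxohex-5-en-1-yl)phosphonate, via sodium lithium dianion 3 (not isolated)
Conditions: NaH, THF, 0 °C; n-BuLi, 0 °C; then 2, 0 °C → rt; aq. HCl quench
Reagents that add atoms: none
Why: γ-alkylation of a β-keto phosphonate 1,3-dianion occurs at the more basic terminal carbanion, so the allyl group should enter only on the methyl side.

Step 2
Reactants: 4 diethyl (2-oxohex-5-en-1-yl)phosphonate; 5 acetone
Product: 6 diethyl (2-methyl-4-oxoocta-2,7-dien-3-yl)phosphonate
Conditions: 5 (excess), TiCl4, pyridine, THF, 0 °C → rt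
Reagents that add atoms: none
Why: the TiCl4–pyridine Knoevenagel condensation is the standard way to condense a ketone with an active methylene group, and it should turn the CH2 between C=O and P=O into the isopropylidene acceptor.

Step 3
Reactants: 6 diethyl (2-methyl-4-oxoocta-2,7-dien-3-yl)phosphonate
Product: 8 diethyl (2-methyl-4,7-dioxohept-2-en-3-yl)phosphonate, via secondary ozonide 7 (not isolated)
Conditions: O3 (to the end point), CH2Cl2, −78 °C; then PPh3, −78 °C → rt
Reagents that add atoms: ozone, [O-][O+]=O
Why: in this ozonolysis ozone should attack the electron-rich monosubstituted alkene far faster than the electron-poor tetrasubstituted isopropylidene unit, and reductive work-up gives the aldehyde.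

Step 4
Reactants: 8 diethyl (2-methyl-4,7-dioxohept-2-en-3-yl)phosphonate
Product: 9 diethyl (7,7-dibromo-2-methyl-4-oxohept-2-en-3-yl)phosphonate
Conditions: P(OPh)3, Br2, CH2Cl2, −78 °C; then 8, −78 → −20 °C
Reagents that add atoms: bromine, BrBr
Why: deoxygenative gem-dibromination with the triphenyl phosphite–bromine adduct converts aldehydes into 1,1-dibromides at low temperature, where the hindered cross-conjugated ketone should not react.

Step 5
Reactants: 9 diethyl (7,7-dibromo-2-methyl-4-oxohept-2-en-3-yl)phosphonate
Product: 10 rac-diethyl [(3R*)-3-bromo-2,2-dimethyl-6-oxocyclohexyl]phosphonate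
Conditions: (Me3Si)3SiH (1.05 equiv) and AIBN (0.1 equiv) by syringe pump, PhH (0.01 M), 80 °C
Reagents that add atoms: none
Why: Proposed new method: the silyl radical abstracts one bromine atom from the CHBr2 group to give a secondary α-bromoalkyl radical at C10, which adds to C11, the β-carbon of the isopropylidene β-keto phosphonate, and the resulting C6 radical, stabilised by the C7 ketone and the phosphoryl group, takes a hydrogen atom from the silane and carries the chain. The closest known reaction type is the stannane- or silane-mediated reductive (Giese-type) radical cyclisation of a halide onto an enone whose carbonyl group lies inside the forming ring, together with the known stepwise mono-reduction of geminal dibromides; what is new is the use of a CHBr2 group as the source of a bromine-retaining radical that closes onto a tetrasubstituted acceptor. Ring A closes in the 6-endo-trig mode, because the 5-exo alternative would need attack at C6, which is fully substituted and the α-carbon of the acceptor, and would leave an unstabilised tertiary radical. The new stereocentre C10 forms without an external controller and is therefore racemic, and the C6 centre is epimerisable and is removed in the next step. The step needs removal of only one bromine and cyclisation before hydrogen transfer: the gem-dibromide is a better bromine-atom donor than the neopentylic monobromide product, the doubly activated acceptor is polarity-matched with the carbon radical and the electrophilic C6 radical with the hydridic silane, and slow addition keeps the silane concentration low. C11 becomes quaternary in the same event, so the C10–Br carbon and the gem-dimethyl carbon of ring A are made together.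

Step 6
Reactants: 10 rac-diethyl [(3R*)-3-bromo-2,2-dimethyl-6-oxocyclohexyl]phosphonate; 11 formaldehyde
Product: 12 rac-4-bromo-3,3-dimethyl-2-methylidenecyclohexan-1-one
Conditions: 11 (37 % aq.), K2CO3, THF–H2O, 0 °C → rt
Reagents that add atoms: none
Why: the Horner–Wadsworth–Emmons olefination of a cyclic β-keto phosphonate with formaldehyde gives the 2-methylene ketone directly and removes the phosphoryl helper, and the mild carbonate base at 0 °C is chosen so that the stabilised carbanion should be trapped by formaldehyde before it can displace the 1,3-related bromide.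

Step 7
Reactants: 12 rac-4-bromo-3,3-dimethyl-2-methylidenecyclohexan-1-one; 13 isoprene
Product: 14 rac-(4R*,6S*)-4-bromo-5,5,9-trimethylspiro[5.5]undec-8-en-1-one
Conditions: 13 (5 equiv), Me2AlCl (0.3 equiv), CH2Cl2, −78 → −20 °C
Reagents that add atoms: none
Why: the Lewis-acid-catalysed Diels–Alder reaction of the 2-methylene ketone with isoprene should give the para adduct (ring-B methyl 1,4 to the spiro carbon), and the diene should add to the exocyclic alkene opposite the axial C11 methyl group of the chair with equatorial bromine, which puts the new C6–C1 bond trans to the C10 bromine and so sets C6 relative to C10.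

Step 8
Reactants: 14 rac-(4R*,6S*)-4-bromo-5,5,9-trimethylspiro[5.5]undec-8-en-1-one
Product: 15 rac-(6R*,10R*)-10-bromo-β-chamigrene
Conditions: Cp2Ti(μ-CH2)(μ-Cl)AlMe2 (Tebbe reagent), pyridine, THF–toluene, −40 °C → rt
Reagents that add atoms: Tebbe reagent Cp2Ti(μ-CH2)(μ-Cl)AlMe2, C[Al](C)C[Ti](Cl)(C1C=CC=C1)C1C=CC=C1
Why: the Tebbe olefination methylenates hindered, enolisable ketones under non-basic conditions through the titanium methylidene and an oxatitanacyclobutane, so the secondary bromide should not be eliminated.

Step 9
Reactants: 15 rac-(6R*,10R*)-10-bromo-β-chamigrene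
Product: 16 (2R,3S,6R,10R)-10-bromo-2,3-epoxy-2,3-dihydro-β-chamigrene
Conditions: D-fructose-derived Shi ketone (30 mol %), KHSO5 (as 2KHSO5·KHSO4·K2SO4), K2CO3, Bu4NHSO4 (cat.), MeCN–dimethoxymethane/aq. Na2B4O7 buffer, 0 °C; chromatography
Reagents that add atoms: potassium peroxymonosulfate KHSO5, [K+].[O-]S(=O)(=O)OO
Why: in the Shi asymmetric epoxidation the chiral dioxirane should attack only the trisubstituted ring alkene and, by the spiro transition-state model, deliver oxygen to the same local face of both enantiomers, so that (6R,10R)-15 gives the epoxide with oxygen on the C11 side and the antipode gives a separable diastereomer (chiral-dioxirane resolution of a racemic cyclic olefin), which fixes the absolute configuration and the C2/C3 face.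

Step 10
Reactants: 16 (2R,3S,6R,10R)-10-bromo-2,3-epoxy-2,3-dihydro-β-chamigrene
Product: 17 (2R,3R,6R,10R)-10-bromo-3-chlorochamigr-7(14)-en-2-ol
Conditions: HCl (1.0 M in Et2O, 1.2 equiv), CH2Cl2, −78 → −30 °C
Reagents that add atoms: hydrogen chloride, Cl
Why: acid-mediated opening of a trisubstituted epoxide by chloride takes place at the tertiary carbon with inversion (Markovnikov-type, borderline SN2), which should give the trans chlorohydrin with C3–Cl on the C7 side and C2–OH on the C11 side, the hindered exocyclic alkene reacting much more slowly at this temperature.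

Step 11
Reactants: 17 (2R,3R,6R,10R)-10-bromo-3-chlorochamigr-7(14)-en-2-ol
Product: 18 (2S,3R,6R,10R)-2,10-dibromo-3-chlorochamigr-7(14)-ene
Conditions: PPh3, CBr4, CH2Cl2, 0 °C → rt
Reagents that add atoms: carbon tetrabromide, BrC(Br)(Br)Br
Why: the Appel reaction replaces the activated hydroxyl group by bromide in an SN2 process with inversion at C2, which should turn the trans chlorohydrin into the cis bromochloride of the target.

**Compound list**
1 | diethyl (2-oxopropyl)phosphonate | CCOP(=O)(CC(C)=O)OCC | starting material
2 | allyl bromide (3-bromoprop-1-ene) | C=CCBr | starting material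
3 | sodium lithium 1,3-dianion of 1 | [CH2-]C(=O)[CH-]P(=O)(OCC)OCC.[Na+].[Li+] | intermediate (not isolated)
4 | diethyl (2-oxohex-5-en-1-yl)phosphonate | CCOP(=O)(CC(=O)CCC=C)OCC | intermediate
5 | acetone | CC(C)=O | starting material
6 | diethyl (2-methyl-4-oxoocta-2,7-dien-3-yl)phosphonate | CCOP(=O)(OCC)C(C(=O)CCC=C)=C(C)C | intermediate
7 | secondary ozonide (1,2,4-trioxolane) of the terminal alkene of 6 | CCOP(=O)(OCC)C(C(=O)CCC1OCOO1)=C(C)C | intermediate (not isolated)
8 | diethyl (2-methyl-4,7-dioxohept-2-en-3-yl)phosphonate | CCOP(=O)(OCC)C(C(=O)CCC=O)=C(C)C | intermediate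
9 | diethyl (7,7-dibromo-2-methyl-4-oxohept-2-en-3-yl)phosphonate | CCOP(=O)(OCC)C(C(=O)CCC(Br)Br)=C(C)C | intermediate
10 | rac-diethyl [(3R*)-3-bromo-2,2-dimethyl-6-oxocyclohexyl]phosphonate (racemate, C1 epimers; 3R drawn) | CCOP(=O)(OCC)C1C(=O)CC[C@@H](Br)C1(C)C | intermediate
11 | formaldehyde | C=O | starting material
12 | rac-4-bromo-3,3-dimethyl-2-methylidenecyclohexan-1-one (racemate; 4R drawn) | C=C1C(=O)CC[C@@H](Br)C1(C)C | intermediate
13 | isoprene (2-methylbuta-1,3-diene) | C=CC(C)=C | starting material
14 | rac-(4R*,6S*)-4-bromo-5,5,9-trimethylspiro[5.5]undec-8-en-1-one (racemate; 4R,6S drawn; new C6–CH2 bond trans to Br) | O=C1CC[C@@H](Br)C(C)(C)[C@@]12CCC(C)=CC2 | intermediate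
15 | rac-(6R*,10R*)-10-bromo-β-chamigrene, i.e. (2R*,6R*)-2-bromo-1,1,9-trimethyl-5-methylidenespiro[5.5]undec-8-ene (racemate; 6R,10R drawn) | C=C1CC[C@@H](Br)C(C)(C)[C@@]12CCC(C)=CC2 | intermediate
16 | (2R,3S,6R,10R)-10-bromo-2,3-epoxy-2,3-dihydro-β-chamigrene (epoxide oxygen on the ring-B face that carries C11) | C=C1CC[C@@H](Br)C(C)(C)[C@@]12CC[C@]3(C)O[C@@H]3C2 | intermediate
17 | (2R,3R,6R,10R)-10-bromo-3-chlorochamigr-7(14)-en-2-ol (trans chlorohydrin) | C=C1CC[C@@H](Br)C(C)(C)[C@@]12CC[C@@](C)(Cl)[C@H](O)C2 | intermediate
18 | (2S,3R,6R,10R)-2,10-dibromo-3-chlorochamigr-7(14)-ene, i.e. (2R,6R,8S,9R)-2,8-dibromo-9-chloro-1,1,9-trimethyl-5-methylidenespiro[5.5]undecane | C=C1CC[C@@H](Br)C(C)(C)[C@@]12CC[C@@](C)(Cl)[C@@H](Br)C2 | target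

Total step count: 11. Longest linear sequence: 11 steps.

**Steps most likely to fail**

Step 5 (proposed new method). What may go wrong is hydrogen-atom transfer to the open-chain α-bromo radical before ring closure, or abstraction of the second bromine, because addition to the twisted tetrasubstituted acceptor may be slow. The fallback sets out from 8 and comes back at 10. A SmI2-mediated reductive ketyl–olefin cyclisation of 8 (SmI2, t-BuOH, THF, −78 °C) should close the same C10–C11 bond by joining the aldehyde carbon to the β-carbon of the isopropylidene acceptor and give diethyl (3-hydroxy-2,2-dimethyl-6-oxocyclohexyl)phosphonate F1. An Appel bromination (PPh3, CBr4, CH2Cl2) would then convert the hydroxyl group into the bromide of 10; its steric course does not matter at this racemic stage, but substitution at the neopentylic carbon is the weak point of this fallback.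

Step 9. What may go wrong is incomplete reagent control of the facial selectivity on the mismatched enantiomer, which would lower the enantiomeric purity of the epoxide and leave the whole resolution to the diastereomer separation. The fallback sets out from 12 and comes back at 12 as a single enantiomer. A Corey–Bakshi–Shibata reduction of racemic 12 ((S)-Me-CBS oxazaborolidine, BH3·SMe2, THF, −20 °C) should give, under reagent control, (1R,4R)-4-bromo-3,3-dimethyl-2-methylidenecyclohexan-1-ol F2 from (R)-12 and (1R,4S)-4-bromo-3,3-dimethyl-2-methylidenecyclohexan-1-ol F3 from (S)-12. After chromatographic separation, F2 is oxidised back with MnO2 to (R)-12, which is carried through steps 7 and 8, so that step 9 then acts on one enantiomer only and in the matched sense.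

Step 11. What may go wrong is elimination or chloride-assisted ionisation (retention or rearrangement) outrunning the SN2 displacement at the hindered C2. The fallback sets out from 17 and comes back at 18. Activation and displacement are separated: the alcohol is converted with Tf2O and pyridine (CH2Cl2, −78 °C) into (2R,3R,6R,10R)-10-bromo-3-chlorochamigr-7(14)-en-2-yl trifluoromethanesulfonate F4, which is then displaced with Bu4NBr in toluene at low temperature, a non-basic and strongly nucleophilic bromide source, with inversion at C2.

**Further compounds**
F1 | step 5 | diethyl (3-hydroxy-2,2-dimethyl-6-oxocyclohexyl)phosphonate (racemic) | CCOP(=O)(OCC)C1C(=O)CCC(O)C1(C)C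
F2 | step 9 | (1R,4R)-4-bromo-3,3-dimethyl-2-methylidenecyclohexan-1-ol | O[C@@H]1CC[C@@H](Br)C(C)(C)C1=C
F3 | step 9 | (1R,4S)-4-bromo-3,3-dimethyl-2-methylidenecyclohexan-1-ol | O[C@@H]1CC[C@H](Br)C(C)(C)C1=C
F4 | step 11 | (2R,3R,6R,10R)-10-bromo-3-chlorochamigr-7(14)-en-2-yl trifluoromethanesulfonate | C=C1CC[C@@H](Br)C(C)(C)[C@@]12CC[C@@](C)(Cl)[C@H](OS(=O)(=O)C(F)(F)F)C2
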